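**Retrosynthetic overview**
1. Target 28 ⇐ α-acetoxy enone 27 (cis-selective hydride at C6) ⇐ silyl dienol ether 26 (C7 acetoxylation).
2. Side chain: C12–C13 bond and the C13 carbinol come from boronate 20 and (R)-butenyl carbamate 22 by lithiation–borylation; 20 ⇐ bicyclic enone 17, which carries a C9 vinyl stub.
3. 17 ⇐ acyclic dienoic acid 14: C4–C5 (cation–olefin) and C5–C6 (acylation) are both made on one alkene carbon in a single acid-mediated operation. Ring A closes first, ring B second, and C5=C10 emerges as the conjugated enone.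
4. 14 ⇐ lactone 8 (lactone carbonyl = C10) by homoprenyl Grignard addition, methylenation and oxidation.
5. 8 ⇐ 5,6-dihydro-2H-pyran-2-one: asymmetric Cu-catalysed methyl addition sets C8, then aldol/dehydration and deconjugative methylation anti to the C8 methyl set C9.

Assumption: halimane numbering is used throughout (ring carbons C1–C10, C17 = 8-Me, C20 = 9-Me, side chain C11–C16); (R)-but-3-en-2-ol and the Josiphos enantiomer that gives the 4R adduct are purchased.

**Step 1**
Reactants: 1 5,6-dihydro-2H-pyran-2-one; 2 acetaldehyde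
Product: 4 (3R,4R)-3-(1-hydroxyethyl)-4-methyloxan-2-one, via bromomagnesium enolate 3 (not isolated)
Conditions: MeMgBr, CuBr·SMe2 (5 mol %), (S,R)-Josiphos (6 mol %), t-BuOMe, −75 °C; then 2, −78 °C
Reagents that add atoms: methylmagnesium bromide, C[Mg]Br
Why: Cu-catalysed asymmetric conjugate addition (Feringa type) sets C4 (future C8) as R under ligand control, and the magnesium enolate is trapped by a tandem aldol anti to the new methyl (that centre is removed in step 2).

**Step 2**
Reactants: 4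
Product: 6 (4R,3E)-3-ethylidene-4-methyloxan-2-one, via mesylate 5 (not isolated)
Conditions: MsCl, Et3N, CH2Cl2, 0 °C; then DBU, rt
Reagents that add atoms: none
Why: Mesylation and E1cB elimination complete the aldol condensation to the conjugated exocyclic alkene without touching C4.

**Step 3**
Reactants: 6
Product: 8 (3R,4R)-3-ethenyl-3,4-dimethyloxan-2-one, via lithium dienolate 7 (not isolated)
Conditions: LDA, THF–HMPA, −78 °C; then MeI, −78 → −40 °C
Reagents that add atoms: iodomethane, CI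
Why: Deconjugative α-alkylation of the extended enolate; MeI enters anti to the adjacent C4 methyl (held pseudoaxial by A1,3 strain), so the vinyl group ends cis and the new methyl trans to it, which fixes future C9.

**Step 4**
Reactants: 8; 9 5-bromo-2-methylpent-2-ene
Product: 11 (3R,4R)-4-ethenyl-1-hydroxy-3,4,9-trimethyldec-8-en-5-one, via Grignard reagent 10 (not isolated)
Conditions: 9, Mg, THF; then 8, THF, −78 → 0 °C
Reagents that add atoms: none
Why: Grignard addition to the lactone stops at the ketone (isolated as the hydroxy ketone/lactol) because the α-quaternary centre and the magnesium hemiketal block a second addition.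

**Step 5**
Reactants: 11
Product: 12 (3R,4R)-4-ethenyl-3,4,9-trimethyl-5-methylidenedec-8-en-1-ol
Conditions: Ph3P=CH2 (3 equiv), toluene, 90 °C
Reagents that add atoms: methylidenetriphenylphosphorane, C=P(c1ccccc1)(c1ccccc1)c1ccccc1
Why: Wittig methylenation of the open-chain ketone installs the 1,1-disubstituted alkene whose CH2 carbon becomes C5.

**Step 6**
Reactants: 12
Product: 14 (3R,4R)-4-ethenyl-3,4,9-trimethyl-5-methylidenedec-8-enoic acid, via aldehyde 13 (not isolated)
Conditions: TEMPO (20 mol %), PhI(OAc)2 (2.2 equiv), MeCN–H2O (1:1), rt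
Reagents that add atoms: water, O
Why: TEMPO/PhI(OAc)2 oxidation (Epp–Widlanski) takes the primary alcohol to the acid and leaves the three alkenes alone.

**Step 7**
Reactants: 14
Product: 17 (3R,4R)-4-ethenyl-3,4,8,8-tetramethyl-3,4,5,6,7,8-hexahydronaphthalen-1(2H)-one, via acyclic mixed anhydride 15 (not isolated), via monocyclic mixed anhydride 16 (not isolated)
Conditions: TFAA (3 equiv), TFA–CH2Cl2 (1:2), 0 °C → rt
Reagents that add atoms: none
Why: Proposed new method: TFAA masks the acid as its mixed anhydride (no lactonisation), TFA protonates the trisubstituted alkene and the C4 cation is captured 6-endo by the CH2 terminus of the 1,1-disubstituted alkene (cyclogeranyl-type cation–olefin cyclisation, ring A), E1 loss gives the ring alkene whose CH carbon C5 is then acylated intramolecularly (Friedel–Crafts/Kondakov alkene acylation, closest precedent 4-(cyclohexenyl)butanoic acid → Δ9,10-octal-1-one, ring B), and loss of the α-proton leaves the conjugated tetrasubstituted enone as thermodynamic sink with C8 and C9 as spectators.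

**Step 8**
Reactants: 17
Product: 19 tert-butyl{[(3R,4R)-4-ethenyl-3,4,8,8-tetramethyl-3,4,5,6,7,8-hexahydronaphthalen-1-yl]oxy}dimethylsilane, via lithium enolate 18 (not isolated)
Conditions: LDA, THF, −78 °C; then TBSCl, HMPA, −78 → 0 °C
Reagents that add atoms: tert-butyldimethylsilyl chloride, CC(C)(C)[Si](C)(C)Cl
Why: Kinetic α′-deprotonation at C7 and O-silylation give the cross-conjugated silyl dienol ether, which masks the ketone for steps 9 and 11 and activates C7 for step 12.

**Step 9**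
Reactants: 19
Product: 20 2-{2-[(1R,2R)-4-(tert-butyldimethylsilyloxy)-1,2,5,5-tetramethyl-1,2,5,6,7,8-hexahydronaphthalen-1-yl]ethyl}-4,4,5,5-tetramethyl-1,3,2-dioxaborolane
Conditions: HBpin, [Ir(cod)Cl]2 (1.5 mol %), dppm (3 mol %), CH2Cl2, rt
Reagents that add atoms: pinacolborane, [H]B1OC(C)(C)C(C)(C)O1
Why: Ir-catalysed anti-Markovnikov hydroboration is selective for the monosubstituted vinyl group over the tri- and tetrasubstituted alkenes.

**Step 10**
Reactants: 21 (R)-but-3-en-2-ol
Product: 22 (R)-but-3-en-2-yl N,N-diisopropylcarbamate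
Conditions: i-Pr2NCOCl, Et3N, CH2Cl2, reflux
Reagents that add atoms: N,N-diisopropylcarbamoyl chloride, CC(C)N(C(C)C)C(=O)Cl
Why: O-carbamoylation gives the Hoppe carbamate without touching the stereocentre.

**Step 11**
Reactants: 20; 22
Product: 26 (8R,9R,13S)-6-(tert-butyldimethylsilyloxy)halima-5(10),6,14-trien-13-ol, via lithiated carbamate 23 (not isolated), via boronate complex 24 (not isolated), via tertiary boronic ester 25 (not isolated)
Conditions: 22, s-BuLi, TMEDA, Et2O, −78 °C; then 20, −78 → 35 °C; then NaOH, H2O2, THF–H2O, 0 °C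
Reagents that add atoms: hydrogen peroxide, OO
Why: Aggarwal lithiation–borylation: retentive lithiation and borylation, 1,2-metallate shift with inversion and retentive C–B oxidation turn the (R)-carbamate stereospecifically into the (13S) tertiary allylic alcohol.

**Step 12**
Reactants: 26
Product: 27 (7R,8S,9R,13S)-7-acetoxy-13-hydroxyhalima-5(10),14-dien-6-one
Conditions: Pb(OAc)4, CH2Cl2, −20 → 0 °C
Reagents that add atoms: lead(IV) acetate, CC(=O)O[Pb](OC(C)=O)(OC(C)=O)OC(C)=O
Why: Rubottom-type α′-acetoxylation of the silyl dienol ether delivers acetate to C7 anti to the C8 methyl, which is also the diequatorial, thermodynamically preferred epimer (7R).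

**Step 13**
Reactants: 27
Product: 28 (6S,7R,8S,9R,13S)-6,13-dihydroxyhalima-5(10),14-dien-7-yl acetate (target)
Conditions: L-Selectride, THF, −78 °C; then AcOH, −78 °C
Reagents that add atoms: none
Why: 1,2-reduction by the bulky hydride anti to the α-acetoxy group (Felkin–Anh, equatorial attack) gives the pseudoaxial 6-OH cis to 7-OAc (6S), and the cold acidic quench suppresses acyl migration.

**Compound list**
1 | 5,6-dihydro-2H-pyran-2-one | O=C1C=CCCO1 | starting material
2 | acetaldehyde | CC=O | starting material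
3 | bromomagnesium enolate of (R)-4-methyloxan-2-one | C[C@@H]1CCOC(O[Mg]Br)=C1 | intermediate (not isolated)
4 | (3R,4R)-3-(1-hydroxyethyl)-4-methyloxan-2-one (trans, carbinol epimers) | CC(O)[C@@H]1C(=O)OCC[C@H]1C | intermediate
5 | methanesulfonate of 4 | CC(OS(C)(=O)=O)[C@@H]1C(=O)OCC[C@H]1C | intermediate (not isolated)
6 | (4R,3E)-3-ethylidene-4-methyloxan-2-one | C/C=C1/C(=O)OCC[C@H]1C | intermediate
7 | lithium dienolate of 6 | C=CC1=C(O[Li])OCC[C@H]1C | intermediate (not isolated)
8 | (3R,4R)-3-ethenyl-3,4-dimethyloxan-2-one (vinyl cis to 4-Me) | C=C[C@@]1(C)C(=O)OCC[C@H]1C | intermediate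
9 | 5-bromo-2-methylpent-2-ene | CC(C)=CCCBr | starting material
10 | (4-methylpent-3-en-1-yl)magnesium bromide | CC(C)=CCC[Mg]Br | intermediate (not isolated)
11 | (3R,4R)-4-ethenyl-1-hydroxy-3,4,9-trimethyldec-8-en-5-one | C=C[C@@](C)(C(=O)CCC=C(C)C)[C@H](C)CCO | intermediate
12 | (3R,4R)-4-ethenyl-3,4,9-trimethyl-5-methylidenedec-8-en-1-ol | C=C[C@@](C)(C(=C)CCC=C(C)C)[C@H](C)CCO | intermediate
13 | (3R,4R)-4-ethenyl-3,4,9-trimethyl-5-methylidenedec-8-enal | C=C[C@@](C)(C(=C)CCC=C(C)C)[C@H](C)CC=O | intermediate (not isolated)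
14 | (3R,4R)-4-ethenyl-3,4,9-trimethyl-5-methylidenedec-8-enoic acid | C=C[C@@](C)(C(=C)CCC=C(C)C)[C@H](C)CC(=O)O | intermediate
15 | mixed trifluoroacetic anhydride of 14 | C=C[C@@](C)(C(=C)CCC=C(C)C)[C@H](C)CC(=O)OC(=O)C(F)(F)F | intermediate (not isolated)
16 | (3R,4R)-4-(6,6-dimethylcyclohex-1-en-1-yl)-3,4-dimethylhex-5-enoic trifluoroacetic anhydride | C=C[C@@](C)(C1=CC(C)(C)CCC1)[C@H](C)CC(=O)OC(=O)C(F)(F)F | intermediate (not isolated)
17 | (3R,4R)-4-ethenyl-3,4,8,8-tetramethyl-3,4,5,6,7,8-hexahydronaphthalen-1(2H)-one | C=C[C@@]1(C)C2=C(C(=O)C[C@H]1C)C(C)(C)CCC2 | intermediate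
18 | lithium α′-enolate of 17 | C=C[C@@]1(C)C2=C(C(O[Li])=C[C@H]1C)C(C)(C)CCC2 | intermediate (not isolated)
19 | TBS dienol ether of 17 | C=C[C@@]1(C)C2=C(C(O[Si](C)(C)C(C)(C)C)=C[C@H]1C)C(C)(C)CCC2 | intermediate
20 | pinacol boronate (C9–CH2CH2–Bpin) | CC1(C)OB(CC[C@@]2(C)C3=C(C(O[Si](C)(C)C(C)(C)C)=C[C@H]2C)C(C)(C)CCC3)OC1(C)C | intermediate
21 | (R)-but-3-en-2-ol | C[C@@H](O)C=C | starting material
22 | (R)-but-3-en-2-yl N,N-diisopropylcarbamate | C[C@@H](OC(=O)N(C(C)C)C(C)C)C=C | intermediate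
23 | α-lithiated 22 | C[C@@]([Li])(OC(=O)N(C(C)C)C(C)C)C=C | intermediate (not isolated)
24 | lithium boronate (ate) complex of 20 and 23 | [Li+].C[C@@]([B-]1(CC[C@@]2(C)C3=C(C(O[Si](C)(C)C(C)(C)C)=C[C@H]2C)C(C)(C)CCC3)OC(C)(C)C(C)(C)O1)(OC(=O)N(C(C)C)C(C)C)C=C | intermediate (not isolated)
25 | tertiary allylic boronic ester (13-Bpin) | C=C[C@@](C)(B1OC(C)(C)C(C)(C)O1)CC[C@@]2(C)C3=C(C(O[Si](C)(C)C(C)(C)C)=C[C@H]2C)C(C)(C)CCC3 | intermediate (not isolated)
26 | (8R,9R,13S)-6-(tert-butyldimethylsilyloxy)halima-5(10),6,14-trien-13-ol | C=C[C@@](C)(O)CC[C@@]1(C)C2=C(C(O[Si](C)(C)C(C)(C)C)=C[C@H]1C)C(C)(C)CCC2 | intermediate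
27 | (7R,8S,9R,13S)-7-acetoxy-13-hydroxyhalima-5(10),14-dien-6-one | C=C[C@@](C)(O)CC[C@@]1(C)C2=C(C(=O)[C@H](OC(C)=O)[C@H]1C)C(C)(C)CCC2 | intermediate
28 | (6S,7R,8S,9R,13S)-6,13-dihydroxyhalima-5(10),14-dien-7-yl acetate | C=C[C@@](C)(O)CC[C@@]1(C)C2=C([C@H](O)[C@H](OC(C)=O)[C@H]1C)C(C)(C)CCC2 | target

**Step count:** 13 steps in total; longest linear sequence 12 steps (1 → 28 through steps 1–9 and 11–13).

**Steps most likely to fail**

Step 7. The C10 cation sits next to quaternary C9, so a 1,2-shift of methyl or vinyl from C9 could compete with proton loss, and the order of the two ring closures is not controlled. The fallback sets out from 12 and forms the rings separately without a free C10 cation. Dess–Martin oxidation gives aldehyde 13, now isolated. Me2AlCl (CH2Cl2, −78 °C) then closes ring B by a type-I carbonyl-ene reaction to (4R,5R)-4-ethenyl-4,5-dimethyl-3-(4-methylpent-3-en-1-ylidene)cyclohexan-1-ol F1. A second Dess–Martin oxidation gives the β,γ-unsaturated ketone F2. MsOH or BF3·OEt2 (CH2Cl2, −20 °C) then closes ring A by attack of the dienol α-carbon C5 on the protonated prenyl alkene, and conjugation brings the sequence back to 17.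

Step 11. Risks are α/γ borylation of the allylic carbenoid, a slow 1,2-shift, and loss of the silyl enol ether in the basic peroxide work-up. The fallback sets out from 20. B-alkyl Suzuki–Miyaura coupling with (E)-3-iodobut-2-en-1-ol (Pd(dppf)Cl2, Ag2O, K2CO3, THF) gives the (13E)-allylic alcohol (8R,9R)-6-(tert-butyldimethylsilyloxy)halima-5(10),6,13-trien-15-ol F3. Sharpless epoxidation (Ti(OiPr)4, L-(+)-DET, TBHP, −20 °C) gives the (13S,14S)-epoxy alcohol F4. I2/PPh3/imidazole gives the epoxy iodide F5. Zn in EtOH (reflux) opens it reductively to the (13S) vinyl carbinol, rejoining the route at 26.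

Step 13. The hydride may give the trans-diol, or the acetyl group may migrate to the cis 6-alkoxide. The fallback sets out from 26 and makes the cis-diol by syn-dihydroxylation instead. CsF/PhNTf2 (DME) converts the silyl dienol ether into the dienyl triflate F6. Pd(OAc)2/PPh3, HCO2H, n-Bu3N (DMF, 60 °C) reduces it to (8R,9R,13S)-halima-5(10),6,14-trien-13-ol F7. OsO4 (1.0 equiv, pyridine, −40 °C; NaHSO3) adds to the ring C6=C7 bond from the face anti to the C8 methyl, giving (6S,7R,8S,9R,13S)-halima-5(10),14-diene-6,7,13-triol F8. Selective acetylation of the less hindered equatorial 7-OH (Ac2O, 2,4,6-collidine, −20 °C, or CAL-B/vinyl acetate) returns to 28.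

**Further compounds**
F1 | step 7 | (4R,5R)-4-ethenyl-4,5-dimethyl-3-(4-methylpent-3-en-1-ylidene)cyclohexan-1-ol | C=C[C@]1(C)[C@H](C)CC(O)CC1=CCC=C(C)C
F2 | step 7 | (4R,5R)-4-ethenyl-4,5-dimethyl-3-(4-methylpent-3-en-1-ylidene)cyclohexan-1-one | C=C[C@]1(C)[C@H](C)CC(=O)CC1=CCC=C(C)C
F3 | step 11 | (8R,9R,13E)-6-(tert-butyldimethylsilyloxy)halima-5(10),6,13-trien-15-ol | OC/C=C(\C)CC[C@@]1(C)C2=C(C(O[Si](C)(C)C(C)(C)C)=C[C@H]1C)C(C)(C)CCC2
F4 | step 11 | (8R,9R,13S,14S)-13,14-epoxy-6-(tert-butyldimethylsilyloxy)halima-5(10),6-dien-15-ol | OC[C@@H]1O[C@@]1(C)CC[C@@]2(C)C3=C(C(O[Si](C)(C)C(C)(C)C)=C[C@H]2C)C(C)(C)CCC3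
F5 | step 11 | (8R,9R,13S,14R)-13,14-epoxy-15-iodo-6-(tert-butyldimethylsilyloxy)halima-5(10),6-diene | IC[C@@H]1O[C@@]1(C)CC[C@@]2(C)C3=C(C(O[Si](C)(C)C(C)(C)C)=C[C@H]2C)C(C)(C)CCC3
F6 | step 13 | (8R,9R,13S)-13-hydroxyhalima-5(10),6,14-trien-6-yl trifluoromethanesulfonate | C=C[C@@](C)(O)CC[C@@]1(C)C2=C(C(OS(=O)(=O)C(F)(F)F)=C[C@H]1C)C(C)(C)CCC2
F7 | step 13 | (8R,9R,13S)-halima-5(10),6,14-trien-13-ol | C=C[C@@](C)(O)CC[C@@]1(C)C2=C(C=C[C@H]1C)C(C)(C)CCC2
F8 | step 13 | (6S,7R,8S,9R,13S)-halima-5(10),14-diene-6,7,13-triol | C=C[C@@](C)(O)CC[C@@]1(C)C2=C([C@H](O)[C@H](O)[C@H]1C)C(C)(C)CCC2
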